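## Retrosynthetic overview
1. Target 7 ⇒ remove the three aryl C–Br bonds (exhaustive SEAr, last step) ⇒ 3,4-dihydroxybenzyl methyl sulfone 4.
2. 4 ⇒ benzylic C–S disconnection ⇒ 3,4-dihydroxybenzyl alcohol 1 (reacting as p-quinone methide 3) + sodium methanesulfinate 2.
3. No ring is formed; the benzene ring is bought with 1.
4. C–S comes before C–Br, so the ipso carbon carries a CH2SO2Me group that cannot be expelled during bromination.

Assumption: the target SMILES has no stereocentre and no stereogenic double bond. The compound is achiral, so "single enantiomer" needs no stereocontrol.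

## Route

Step 1
Reactants: 1 3,4-dihydroxybenzyl alcohol; 2 sodium methanesulfinate
Product: 4 3,4-dihydroxybenzyl methyl sulfone, via p-quinone methide 3 (not isolated)
Conditions: MeSO2Na (2.5 equiv), HCO2H–H2O (1:1), N2, 50 °C
Reagents that add atoms: sodium methanesulfinate (2), CS(=O)[O-].[Na+]
Why: Acid-promoted dehydration of the p-hydroxybenzylic alcohol gives quinone methide 3 (or its O-protonated benzylic cation), and the excess soft S-nucleophile traps it by 1,6-conjugate addition (dehydrative SN1-type sulfonylation) far faster than a catechol ring can, rearomatising to the thermodynamically favoured sulfone; no stereocentre is formed.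

Step 2
Reactants: 4 3,4-dihydroxybenzyl methyl sulfone
Product: 7 2,3,6-tribromo-4,5-dihydroxybenzyl methyl sulfone (target), via monobromide 5 (not isolated), via dibromide 6 (not isolated)
Conditions: Br2 (3.2 equiv), AcOH, dark, rt then 50 °C
Reagents that add atoms: bromine, BrBr
Why: This is exhaustive electrophilic aromatic bromination, since every free ring CH is ortho or para to a free OH (para to the 3-OH first, then ortho to the 4-OH, then ortho to the 3-OH, as in catechol to tetrabromocatechol), while the ipso CH2SO2Me cannot leave as a cation and the sulfone and its α-CH2 are inert to Br2/HBr/AcOH; no stereocentre is formed.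

## Compound list
1 | 3,4-dihydroxybenzyl alcohol (4-(hydroxymethyl)benzene-1,2-diol) | OCc1ccc(O)c(O)c1 | starting material
2 | sodium methanesulfinate | CS(=O)[O-].[Na+] | starting material
3 | 2-hydroxy-4-methylidenecyclohexa-2,5-dien-1-one (p-quinone methide) | C=C1C=CC(=O)C(O)=C1 | intermediate
4 | 3,4-dihydroxybenzyl methyl sulfone (4-[(methylsulfonyl)methyl]benzene-1,2-diol) | CS(=O)(=O)Cc1ccc(O)c(O)c1 | intermediate
5 | 2-bromo-4,5-dihydroxybenzyl methyl sulfone | CS(=O)(=O)Cc1cc(O)c(O)cc1Br | intermediate
6 | 2,3-dibromo-4,5-dihydroxybenzyl methyl sulfone | CS(=O)(=O)Cc1cc(O)c(O)c(Br)c1Br | intermediate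
7 | 2,3,6-tribromo-4,5-dihydroxybenzyl methyl sulfone (3,4,6-tribromo-5-[(methylsulfonyl)methyl]benzene-1,2-diol) | CS(=O)(=O)Cc1c(Br)c(O)c(O)c(Br)c1Br | target

Total step count: 2
Longest linear sequence: 2

## Steps most likely to fail
The route has only two steps, so both are ranked and there is no third.

**First, step 1.** The risks are:
- acid-induced self-condensation of 1 to diarylmethane oligomers;
- disproportionation of the sulfinic acid;
- ring sulfonylation if air makes some o-quinone.

The fallback replaces the quinone-methide chemistry with a plain SN2 on a protected ring. It sets out from 2. Compound 2 is alkylated with bought 3,4-dimethoxybenzyl chloride F1 (DMF, 60 °C) to give 3,4-dimethoxybenzyl methyl sulfone F2. Both methyl ethers are then cleaved with BBr3 (3 equiv, CH2Cl2, −78 °C to rt, water work-up). This comes back to the route at 4.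

**Second, step 2.** The risks are:
- the reaction stalls at dibromide 6, because the last position lies between OH and CH2SO2Me;
- Br2 oxidises the catechol to the o-quinone; a bisulfite wash returns small amounts of quinone to the catechol.

The fallback puts the bromines on before the sulfone and forms the C–S bond last. It sets out from 2, the only route compound it keeps, and from bought 4-methylcatechol F3. Br2 (3.1 equiv, AcOH, rt) gives 3,4,6-tribromo-5-methylbenzene-1,2-diol F4. Ac2O with cat. H2SO4 gives 3,4,6-tribromo-5-methyl-1,2-phenylene diacetate F5. Wohl–Ziegler bromination (NBS, AIBN, PhCF3, reflux) gives 3,4,6-tribromo-5-(bromomethyl)-1,2-phenylene diacetate F6. SN2 with 2 (DMF, rt) gives 3,4,6-tribromo-5-[(methylsulfonyl)methyl]-1,2-phenylene diacetate F7. Acid-catalysed methanolysis (cat. H2SO4, MeOH, 50 °C) then comes back to the route at 7. Acid is used rather than base because base would expel methanesulfinate from the p-hydroxybenzyl sulfone through a quinone methide.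

## Further compounds
F1 | step 1 | 3,4-dimethoxybenzyl chloride (bought) | COc1ccc(CCl)cc1OC
F2 | step 1 | 3,4-dimethoxybenzyl methyl sulfone | COc1ccc(CS(C)(=O)=O)cc1OC
F3 | step 2 | 4-methylcatechol (bought) | Cc1ccc(O)c(O)c1
F4 | step 2 | 3,4,6-tribromo-5-methylbenzene-1,2-diol | Cc1c(Br)c(O)c(O)c(Br)c1Br
F5 | step 2 | 3,4,6-tribromo-5-methyl-1,2-phenylene diacetate | Cc1c(Br)c(OC(C)=O)c(OC(C)=O)c(Br)c1Br
F6 | step 2 | 3,4,6-tribromo-5-(bromomethyl)-1,2-phenylene diacetate | BrCc1c(Br)c(OC(C)=O)c(OC(C)=O)c(Br)c1Br
F7 | step 2 | 3,4,6-tribromo-5-[(methylsulfonyl)methyl]-1,2-phenylene diacetate | CS(=O)(=O)Cc1c(Br)c(OC(C)=O)c(OC(C)=O)c(Br)c1Br
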